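**Retrosynthetic overview**
1. The oxirane (the only ring of the target) is closed last from chlorohydrin 27 ⇐ CBS reduction of chloromethyl ketone 26 ⇐ acid 23 + diazomethane (C1).
2. C3(Cl)/C4(Br): acid 23 ⇐ bromide opening (inversion at C4) of α‑chloro‑β‑lactone 22 ⇐ enolate chlorination of lactone 20 ⇐ Evans syn‑aldol of aldehyde 15 with the (R)‑propionyl oxazolidinone (C2, C3, CH3).
3. C6(Cl)/C7(Br)/C8: 15 ⇐ chloride opening (inversion at C6) of α‑bromo‑β‑lactone 10 ⇐ enolate bromination of lactone 8 ⇐ Evans syn‑aldol of 3‑silyloxypropanal 3 with the (S)‑propionyl oxazolidinone (C7, C8, CH3); CO2H → CH2Cl.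
4. Ring order: oxetan‑2‑one 8 (C6–C8) is formed and opened, then oxetan‑2‑one 20 (C2–C4) is formed and opened, then the oxirane.

Assumption: the chain is labelled C1 (oxirane CH2) to C8 (CH2Cl); the given SMILES then reads (2S,3R,4R,6S,7S), i.e. (S)‑2‑[(2R,3R,5S,6S)‑3,6‑dibromo‑2,5,7‑trichloro‑6‑methylheptan‑2‑yl]oxirane.

**Route**

Step 1
Reactants: 1 propane‑1,3‑diol
Product: 2 3‑[(tert‑butyldiphenylsilyl)oxy]propan‑1‑ol
Conditions: NaH (1.0 equiv), THF, 0 °C → rt; then t‑BuPh2SiCl (1.0 equiv)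
Reagents that add atoms: tert‑butyl(chloro)diphenylsilane, CC(C)(C)[Si](Cl)(c1ccccc1)c1ccccc1
Why: O‑silylation of the sparingly soluble monosodium alkoxide gives the mono‑silyl ether selectively; no stereocentre is involved.

Step 2
Reactants: 2 3‑[(tert‑butyldiphenylsilyl)oxy]propan‑1‑ol
Product: 3 3‑[(tert‑butyldiphenylsilyl)oxy]propanal
Conditions: TEMPO (10 mol %), PhI(OAc)2 (1.1 equiv), CH2Cl2, rt
Reagents that add atoms: none
Why: TEMPO/PhI(OAc)2 (oxoammonium) oxidation stops at the aldehyde and leaves the silyl ether untouched.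

Step 3
Reactants: 3 3‑[(tert‑butyldiphenylsilyl)oxy]propanal, 4 (S)‑4‑benzyl‑3‑propionyloxazolidin‑2‑one
Product: 6 (S)‑4‑benzyl‑3‑{(2S,3R)‑5‑[(tert‑butyldiphenylsilyl)oxy]‑3‑hydroxy‑2‑methylpentanoyl}oxazolidin‑2‑one, via Z‑boron enolate 5 (not isolated)
Conditions: n‑Bu2BOTf (1.1 equiv), i‑Pr2NEt (1.2 equiv), CH2Cl2, 0 °C; 3, −78 → 0 °C; then pH 7 buffer, MeOH, 30% H2O2, 0 °C
Reagents that add atoms: none
Why: Evans syn‑aldol reaction; the Z‑boron enolate reacts through a Zimmerman–Traxler chair on the face away from the benzyl group, forming the C6–C7 bond and setting the carbinol C6 as (R) (C7 is erased later).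

Step 4
Reactants: 6 (S)‑4‑benzyl‑3‑{(2S,3R)‑5‑[(tert‑butyldiphenylsilyl)oxy]‑3‑hydroxy‑2‑methylpentanoyl}oxazolidin‑2‑one
Product: 7 (2S,3R)‑5‑[(tert‑butyldiphenylsilyl)oxy]‑3‑hydroxy‑2‑methylpentanoic acid
Conditions: LiOH (2 equiv), 30% H2O2 (4 equiv), THF/H2O 3:1, 0 °C; Na2SO3; HCl to pH 2–3
Reagents that add atoms: hydrogen peroxide, OO
Why: Lithium hydroperoxide cleaves the exocyclic imide carbonyl selectively (standard auxiliary removal) without touching either stereocentre.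

Step 5
Reactants: 7 (2S,3R)‑5‑[(tert‑butyldiphenylsilyl)oxy]‑3‑hydroxy‑2‑methylpentanoic acid
Product: 8 (3S,4R)‑4‑{2‑[(tert‑butyldiphenylsilyl)oxy]ethyl}‑3‑methyloxetan‑2‑one (cis)
Conditions: PhSO2Cl (2 equiv), pyridine, 0 → 4 °C, 16 h
Reagents that add atoms: none
Why: Adam β‑lactonisation; the carboxyl group is activated as the mixed sulfonic anhydride and attacked by the β‑hydroxyl, so the ring closes with retention at both centres.

Step 6
Reactants: 8 (3S,4R)‑4‑{2‑[(tert‑butyldiphenylsilyl)oxy]ethyl}‑3‑methyloxetan‑2‑one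
Product: 10 (3R,4R)‑3‑bromo‑4‑{2‑[(tert‑butyldiphenylsilyl)oxy]ethyl}‑3‑methyloxetan‑2‑one, via lithium lactone enolate 9 (not isolated)
Conditions: LiN(i‑Pr)2 (1.1 equiv), THF, −78 °C, 20 min; BrCl2CCCl2Br (1.2 equiv), −78 °C
Reagents that add atoms: 1,2‑dibromo‑1,1,2,2‑tetrachloroethane, BrC(Cl)(Cl)C(Cl)(Cl)Br
Why: α‑Bromination of a β‑lactone enolate; electrophilic bromine attacks the flat four‑membered enolate anti to the C4 side chain, creating the quaternary C7–Br centre with bromine trans to the chain (minor cis isomer removed by chromatography).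

Step 7
Reactants: 10 (3R,4R)‑3‑bromo‑4‑{2‑[(tert‑butyldiphenylsilyl)oxy]ethyl}‑3‑methyloxetan‑2‑one
Product: 11 (2S,3S)‑2‑bromo‑5‑[(tert‑butyldiphenylsilyl)oxy]‑3‑chloro‑2‑methylpentanoic acid
Conditions: HCl (4 M in 1,4‑dioxane, 10 equiv), Et4NCl (2 equiv), CH2Cl2, 0 °C → rt
Reagents that add atoms: hydrogen chloride, Cl
Why: Acid‑promoted alkyl–oxygen cleavage of the β‑lactone; chloride attacks the protonated strained ring in an SN2 reaction with inversion, giving the (S)‑chloride at C6, and the ring geometry keeps the α‑bromine from bridging.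

Step 8
Reactants: 11 (2S,3S)‑2‑bromo‑5‑[(tert‑butyldiphenylsilyl)oxy]‑3‑chloro‑2‑methylpentanoic acid
Product: 12 (2S,3S)‑2‑bromo‑5‑[(tert‑butyldiphenylsilyl)oxy]‑3‑chloro‑2‑methylpentan‑1‑ol
Conditions: BH3·SMe2 (2.5 equiv), THF, 0 °C → rt; MeOH
Reagents that add atoms: none
Why: Borane reduces the carboxylic acid chemoselectively without touching C–Br, C–Cl or the silyl ether, and the neutral conditions avoid epoxide formation from the bromohydrin.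

Step 9
Reactants: 12 (2S,3S)‑2‑bromo‑5‑[(tert‑butyldiphenylsilyl)oxy]‑3‑chloro‑2‑methylpentan‑1‑ol
Product: 13 {[(3S,4S)‑4‑bromo‑3,5‑dichloro‑4‑methylpentyl]oxy}(tert‑butyl)diphenylsilane
Conditions: PPh3 (1.5 equiv), CCl4/CH2Cl2 1:2, 40 °C
Reagents that add atoms: carbon tetrachloride, ClC(Cl)(Cl)Cl
Why: Appel reaction; the ion‑paired chloride displaces Ph3P=O at the primary carbon in a non‑ionising medium, a process that tolerates neopentyl‑type centres without rearrangement, and no stereocentre is touched.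

Step 10
Reactants: 13 {[(3S,4S)‑4‑bromo‑3,5‑dichloro‑4‑methylpentyl]oxy}(tert‑butyl)diphenylsilane
Product: 14 (3S,4S)‑4‑bromo‑3,5‑dichloro‑4‑methylpentan‑1‑ol
Conditions: HF·pyridine, THF/pyridine, 0 °C → rt
Reagents that add atoms: none
Why: Fluoride‑mediated desilylation under buffered, non‑basic conditions frees the primary alcohol without eliminating HBr or HCl.

Step 11
Reactants: 14 (3S,4S)‑4‑bromo‑3,5‑dichloro‑4‑methylpentan‑1‑ol
Product: 15 (3S,4S)‑4‑bromo‑3,5‑dichloro‑4‑methylpentanal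
Conditions: TEMPO (10 mol %), PhI(OAc)2 (1.2 equiv), CH2Cl2, rt; used crude
Reagents that add atoms: none
Why: TEMPO/PhI(OAc)2 oxidation under neutral conditions gives the β‑chloro aldehyde without E1cB loss of HCl.

Step 12
Reactants: 15 (3S,4S)‑4‑bromo‑3,5‑dichloro‑4‑methylpentanal, 16 (R)‑4‑benzyl‑3‑propionyloxazolidin‑2‑one
Product: 18 (R)‑4‑benzyl‑3‑[(2R,3S,5S,6S)‑6‑bromo‑5,7‑dichloro‑3‑hydroxy‑2,6‑dimethylheptanoyl]oxazolidin‑2‑one, via Z‑boron enolate 17 (not isolated)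
Conditions: n‑Bu2BOTf (1.1 equiv), i‑Pr2NEt (1.2 equiv), CH2Cl2, 0 °C; 15, −78 → 0 °C; then pH 7 buffer, MeOH, 30% H2O2, 0 °C
Reagents that add atoms: none
Why: Second Evans syn‑aldol reaction with the enantiomeric auxiliary; reagent control through the Zimmerman–Traxler chair forms the C3–C4 bond and sets the carbinol C4 as (S) irrespective of the remote halogenated centres.

Step 13
Reactants: 18 (R)‑4‑benzyl‑3‑[(2R,3S,5S,6S)‑6‑bromo‑5,7‑dichloro‑3‑hydroxy‑2,6‑dimethylheptanoyl]oxazolidin‑2‑one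
Product: 19 (2R,3S,5S,6S)‑6‑bromo‑5,7‑dichloro‑3‑hydroxy‑2,6‑dimethylheptanoic acid
Conditions: LiOH (2 equiv), 30% H2O2 (4 equiv), THF/H2O 3:1, 0 °C, 1 h; Na2SO3; HCl to pH 2
Reagents that add atoms: hydrogen peroxide, OO
Why: Lithium hydroperoxide cleaves the exocyclic imide at 0 °C faster than it attacks the deactivated alkyl halides, releasing the acid and the auxiliary.

Step 14
Reactants: 19 (2R,3S,5S,6S)‑6‑bromo‑5,7‑dichloro‑3‑hydroxy‑2,6‑dimethylheptanoic acid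
Product: 20 (3R,4S)‑4‑[(2S,3S)‑3‑bromo‑2,4‑dichloro‑3‑methylbutyl]‑3‑methyloxetan‑2‑one (cis)
Conditions: PhSO2Cl (2 equiv), pyridine, 0 → 4 °C, 16 h
Reagents that add atoms: none
Why: Adam β‑lactonisation by carboxyl activation closes the second oxetan‑2‑one with retention at C3 and C4.

Step 15
Reactants: 20 (3R,4S)‑4‑[(2S,3S)‑3‑bromo‑2,4‑dichloro‑3‑methylbutyl]‑3‑methyloxetan‑2‑one
Product: 22 (3S,4S)‑4‑[(2S,3S)‑3‑bromo‑2,4‑dichloro‑3‑methylbutyl]‑3‑chloro‑3‑methyloxetan‑2‑one, via lithium lactone enolate 21 (not isolated)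
Conditions: LiN(i‑Pr)2 (1.05 equiv), THF, −78 °C, 10 min; Cl3CCCl3 (1.3 equiv), −78 °C
Reagents that add atoms: hexachloroethane, ClC(Cl)(Cl)C(Cl)(Cl)Cl
Why: α‑Chlorination of the β‑lactone enolate; kinetic deprotonation at −78 °C outpaces elimination of the alkyl halides, and chlorine enters anti to the C4 side chain to give the tertiary C3–Cl centre.

Step 16
Reactants: 22 (3S,4S)‑4‑[(2S,3S)‑3‑bromo‑2,4‑dichloro‑3‑methylbutyl]‑3‑chloro‑3‑methyloxetan‑2‑one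
Product: 23 (2R,3R,5S,6S)‑3,6‑dibromo‑2,5,7‑trichloro‑2,6‑dimethylheptanoic acid
Conditions: HBr (33% in AcOH, 10 equiv), Bu4NBr (1 equiv), CH2Cl2, 0 °C → rt
Reagents that add atoms: hydrogen bromide, Br
Why: Acid‑promoted SN2 ring opening of the β‑lactone by bromide with inversion installs the (R)‑bromide at C4 next to the C3 chloride, which cannot bridge inside the ring.

Step 17
Reactants: 23 (2R,3R,5S,6S)‑3,6‑dibromo‑2,5,7‑trichloro‑2,6‑dimethylheptanoic acid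
Product: 25 (3R,4R,6S,7S)‑4,7‑dibromo‑3,6,8‑trichloro‑1‑diazo‑3,7‑dimethyloctan‑2‑one, via acid chloride 24 (not isolated)
Conditions: (COCl)2 (1.5 equiv), DMF (cat.), CH2Cl2, 0 °C → rt; evaporate; CH2N2 (3 equiv), Et2O, 0 °C
Reagents that add atoms: diazomethane, C=[N+]=[N-]
Why: Arndt–Eistert‑type acylation of diazomethane by the acid chloride adds C1; the α‑carbon is quaternary, so neither ketene formation nor epimerisation is possible.

Step 18
Reactants: 25 (3R,4R,6S,7S)‑4,7‑dibromo‑3,6,8‑trichloro‑1‑diazo‑3,7‑dimethyloctan‑2‑one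
Product: 26 (3R,4R,6S,7S)‑4,7‑dibromo‑1,3,6,8‑tetrachloro‑3,7‑dimethyloctan‑2‑one
Conditions: HCl (2 M in Et2O, 1.5 equiv), Et2O, 0 °C
Reagents that add atoms: hydrogen chloride, Cl
Why: Protonation of the diazoketone and SN2 displacement of N2 by chloride (Nierenstein‑type hydrochlorination) gives the chloromethyl ketone.

Step 19
Reactants: 26 (3R,4R,6S,7S)‑4,7‑dibromo‑1,3,6,8‑tetrachloro‑3,7‑dimethyloctan‑2‑one
Product: 27 (2S,3R,4R,6S,7S)‑4,7‑dibromo‑1,3,6,8‑tetrachloro‑3,7‑dimethyloctan‑2‑ol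
Conditions: (R)‑Me‑CBS oxazaborolidine [(R)‑1‑methyl‑3,3‑diphenyltetrahydro‑1H,3H‑pyrrolo[1,2‑c][1,3,2]oxazaborole] (0.5 equiv), BH3·SMe2 (1.0 equiv), THF, −20 °C; MeOH
Reagents that add atoms: none
Why: Corey–Bakshi–Shibata reduction; the catalyst delivers hydride to the face that keeps the quaternary carbon away from boron, and this is also the polar Felkin–Anh (Cornforth) face of the α‑chloro ketone (hydride anti to C–Cl, past the methyl group), so catalyst and substrate both favour the (2S)‑alcohol.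

Step 20
Reactants: 27 (2S,3R,4R,6S,7S)‑4,7‑dibromo‑1,3,6,8‑tetrachloro‑3,7‑dimethyloctan‑2‑ol
Product: 28 (S)‑2‑[(2R,3R,5S,6S)‑3,6‑dibromo‑2,5,7‑trichloro‑6‑methylheptan‑2‑yl]oxirane
Conditions: K2CO3 (1.5 equiv), MeOH, 0 °C, 1 h
Reagents that add atoms: none
Why: Intramolecular Williamson etherification (3‑exo‑tet) of the chlorohydrin closes the oxirane with retention at C2, the primary C1 chloride being displaced far faster than any of the hindered halides.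

**Compound list**

1 | propane‑1,3‑diol | OCCCO | starting material
2 | 3‑[(tert‑butyldiphenylsilyl)oxy]propan‑1‑ol | OCCCO[Si](c1ccccc1)(c1ccccc1)C(C)(C)C | intermediate
3 | 3‑[(tert‑butyldiphenylsilyl)oxy]propanal | O=CCCO[Si](c1ccccc1)(c1ccccc1)C(C)(C)C | intermediate
4 | (S)‑4‑benzyl‑3‑propionyloxazolidin‑2‑one | CCC(=O)N1C(=O)OC[C@@H]1Cc1ccccc1 | starting material
5 | (S)‑4‑benzyl‑3‑[(Z)‑1‑(dibutylboranyloxy)prop‑1‑en‑1‑yl]oxazolidin‑2‑one | C/C=C(\OB(CCCC)CCCC)N1C(=O)OC[C@@H]1Cc1ccccc1 | intermediate (not isolated)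
6 | (S)‑4‑benzyl‑3‑{(2S,3R)‑5‑[(tert‑butyldiphenylsilyl)oxy]‑3‑hydroxy‑2‑methylpentanoyl}oxazolidin‑2‑one | O=C(N1C(=O)OC[C@@H]1Cc1ccccc1)[C@@H](C)[C@H](O)CCO[Si](c1ccccc1)(c1ccccc1)C(C)(C)C | intermediate
7 | (2S,3R)‑5‑[(tert‑butyldiphenylsilyl)oxy]‑3‑hydroxy‑2‑methylpentanoic acid | OC(=O)[C@@H](C)[C@H](O)CCO[Si](c1ccccc1)(c1ccccc1)C(C)(C)C | intermediate
8 | (3S,4R)‑4‑{2‑[(tert‑butyldiphenylsilyl)oxy]ethyl}‑3‑methyloxetan‑2‑one | C[C@@H]1C(=O)O[C@@H]1CCO[Si](c1ccccc1)(c1ccccc1)C(C)(C)C | intermediate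
9 | lithium (R)‑4‑{2‑[(tert‑butyldiphenylsilyl)oxy]ethyl}‑3‑methyl‑4H‑oxet‑2‑olate | CC1=C([O-])O[C@@H]1CCO[Si](c1ccccc1)(c1ccccc1)C(C)(C)C.[Li+] | intermediate (not isolated)
10 | (3R,4R)‑3‑bromo‑4‑{2‑[(tert‑butyldiphenylsilyl)oxy]ethyl}‑3‑methyloxetan‑2‑one | C[C@]1(Br)C(=O)O[C@@H]1CCO[Si](c1ccccc1)(c1ccccc1)C(C)(C)C | intermediate
11 | (2S,3S)‑2‑bromo‑5‑[(tert‑butyldiphenylsilyl)oxy]‑3‑chloro‑2‑methylpentanoic acid | OC(=O)[C@](C)(Br)[C@@H](Cl)CCO[Si](c1ccccc1)(c1ccccc1)C(C)(C)C | intermediate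
12 | (2S,3S)‑2‑bromo‑5‑[(tert‑butyldiphenylsilyl)oxy]‑3‑chloro‑2‑methylpentan‑1‑ol | OC[C@](C)(Br)[C@@H](Cl)CCO[Si](c1ccccc1)(c1ccccc1)C(C)(C)C | intermediate
13 | {[(3S,4S)‑4‑bromo‑3,5‑dichloro‑4‑methylpentyl]oxy}(tert‑butyl)diphenylsilane | ClC[C@](C)(Br)[C@@H](Cl)CCO[Si](c1ccccc1)(c1ccccc1)C(C)(C)C | intermediate
14 | (3S,4S)‑4‑bromo‑3,5‑dichloro‑4‑methylpentan‑1‑ol | ClC[C@](C)(Br)[C@@H](Cl)CCO | intermediate
15 | (3S,4S)‑4‑bromo‑3,5‑dichloro‑4‑methylpentanal | ClC[C@](C)(Br)[C@@H](Cl)CC=O | intermediate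
16 | (R)‑4‑benzyl‑3‑propionyloxazolidin‑2‑one | CCC(=O)N1C(=O)OC[C@H]1Cc1ccccc1 | starting material
17 | (R)‑4‑benzyl‑3‑[(Z)‑1‑(dibutylboranyloxy)prop‑1‑en‑1‑yl]oxazolidin‑2‑one | C/C=C(\OB(CCCC)CCCC)N1C(=O)OC[C@H]1Cc1ccccc1 | intermediate (not isolated)
18 | (R)‑4‑benzyl‑3‑[(2R,3S,5S,6S)‑6‑bromo‑5,7‑dichloro‑3‑hydroxy‑2,6‑dimethylheptanoyl]oxazolidin‑2‑one | O=C(N1C(=O)OC[C@H]1Cc1ccccc1)[C@H](C)[C@@H](O)C[C@H](Cl)[C@@](C)(Br)CCl | intermediate
19 | (2R,3S,5S,6S)‑6‑bromo‑5,7‑dichloro‑3‑hydroxy‑2,6‑dimethylheptanoic acid | OC(=O)[C@H](C)[C@@H](O)C[C@H](Cl)[C@@](C)(Br)CCl | intermediate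
20 | (3R,4S)‑4‑[(2S,3S)‑3‑bromo‑2,4‑dichloro‑3‑methylbutyl]‑3‑methyloxetan‑2‑one | C[C@H]1C(=O)O[C@H]1C[C@H](Cl)[C@@](C)(Br)CCl | intermediate
21 | lithium (S)‑4‑[(2S,3S)‑3‑bromo‑2,4‑dichloro‑3‑methylbutyl]‑3‑methyl‑4H‑oxet‑2‑olate | CC1=C([O-])O[C@H]1C[C@H](Cl)[C@@](C)(Br)CCl.[Li+] | intermediate (not isolated)
22 | (3S,4S)‑4‑[(2S,3S)‑3‑bromo‑2,4‑dichloro‑3‑methylbutyl]‑3‑chloro‑3‑methyloxetan‑2‑one | C[C@@]1(Cl)C(=O)O[C@H]1C[C@H](Cl)[C@@](C)(Br)CCl | intermediate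
23 | (2R,3R,5S,6S)‑3,6‑dibromo‑2,5,7‑trichloro‑2,6‑dimethylheptanoic acid | OC(=O)[C@@](C)(Cl)[C@H](Br)C[C@H](Cl)[C@@](C)(Br)CCl | intermediate
24 | (2R,3R,5S,6S)‑3,6‑dibromo‑2,5,7‑trichloro‑2,6‑dimethylheptanoyl chloride | ClC(=O)[C@@](C)(Cl)[C@H](Br)C[C@H](Cl)[C@@](C)(Br)CCl | intermediate (not isolated)
25 | (3R,4R,6S,7S)‑4,7‑dibromo‑3,6,8‑trichloro‑1‑diazo‑3,7‑dimethyloctan‑2‑one | [N-]=[N+]=CC(=O)[C@@](C)(Cl)[C@H](Br)C[C@H](Cl)[C@@](C)(Br)CCl | intermediate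
26 | (3R,4R,6S,7S)‑4,7‑dibromo‑1,3,6,8‑tetrachloro‑3,7‑dimethyloctan‑2‑one | ClCC(=O)[C@@](C)(Cl)[C@H](Br)C[C@H](Cl)[C@@](C)(Br)CCl | intermediate
27 | (2S,3R,4R,6S,7S)‑4,7‑dibromo‑1,3,6,8‑tetrachloro‑3,7‑dimethyloctan‑2‑ol | ClC[C@H](O)[C@@](C)(Cl)[C@H](Br)C[C@H](Cl)[C@@](C)(Br)CCl | intermediate
28 | (S)‑2‑[(2R,3R,5S,6S)‑3,6‑dibromo‑2,5,7‑trichloro‑6‑methylheptan‑2‑yl]oxirane | C[C@](Cl)([C@H](Br)C[C@H](Cl)[C@@](C)(Br)CCl)[C@@H]1CO1 | target

**Step count and risks**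

Total steps: 20. Longest linear sequence: 20 steps (fully linear from propane‑1,3‑diol).

Risk 1, step 9 (primary alcohol to chloride next to the tertiary bromide). The C7 bromine can bridge to the activated primary carbon, and opening of that bromonium ion at the tertiary carbon would give the isomeric tertiary chloride/primary bromide. The fallback brings bromine in last, so that no bromine is present when C8 is chlorinated. It sets out from lactone 8 and rejoins at 13. The enolate 9 is hydroxylated with 2‑(phenylsulfonyl)‑3‑phenyloxaziridine, anti to the side chain, to give (3R,4R)‑4‑{2‑[(tert‑butyldiphenylsilyl)oxy]ethyl}‑3‑hydroxy‑3‑methyloxetan‑2‑one F1. HCl/Et4NCl opens it with inversion to (2S,3S)‑5‑[(tert‑butyldiphenylsilyl)oxy]‑3‑chloro‑2‑hydroxy‑2‑methylpentanoic acid F2. BH3·SMe2 reduces this to (2S,3S)‑5‑[(tert‑butyldiphenylsilyl)oxy]‑3‑chloro‑2‑methylpentane‑1,2‑diol F3. Appel chlorination (PPh3, CCl4) of the primary hydroxyl gives (2S,3S)‑5‑[(tert‑butyldiphenylsilyl)oxy]‑1,3‑dichloro‑2‑methylpentan‑2‑ol F4. Finally Me3SiBr in CH2Cl2 at −20 °C exchanges the tertiary hydroxyl for bromide. This last exchange is the uncertain point: a tertiary centre flanked by two β‑chlorines should ionise only with assistance from an anti chlorine, and bromide opening of the chloronium ion at the tertiary carbon would give net retention and hence 13.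

Risk 2, step 7 (SN2 opening of a β‑lactone at a carbon next to a quaternary centre; the same concern applies to step 16). If HCl is too slow or attacks the silyl ether, the fallback uses oxyphosphonium activation under aprotic conditions. It sets out from 10 and rejoins at 12, skipping acid 11. Ph3PCl2 (from PPh3 and Cl3CCCl3) in MeCN opens the lactone, chloride still entering with inversion, to give (2R,3S)‑2‑bromo‑5‑[(tert‑butyldiphenylsilyl)oxy]‑3‑chloro‑2‑methylpentanoyl chloride F5. LiAlH(O‑t‑Bu)3 in THF at −78 °C then reduces F5 directly to alcohol 12.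

Risk 3, step 15 (strong base on a substrate that carries a tertiary bromide and two chlorides, plus the facial selectivity of chlorination). The fallback installs the C3/C4 halogens by alkene bromochlorination instead. It sets out from aldehyde 15 and rejoins at acid 23, bypassing steps 12 to 16. Still–Gennari olefination (ethyl 2‑[bis(2,2,2‑trifluoroethoxy)phosphoryl]propanoate, KN(SiMe3)2, 18‑crown‑6, THF, −78 °C) gives ethyl (2Z,5S,6S)‑6‑bromo‑5,7‑dichloro‑2,6‑dimethylhept‑2‑enoate F6. i‑Bu2AlH at −78 °C gives (2Z,5S,6S)‑6‑bromo‑5,7‑dichloro‑2,6‑dimethylhept‑2‑en‑1‑ol F7. Catalytic enantioselective bromochlorination of this allylic alcohol (N‑bromosuccinimide, ClTi(O‑i‑Pr)3, 20 mol % chiral tridentate Schiff‑base ligand, hexanes, −20 °C) is an anti addition to the Z alkene and gives (2R,3R,5S,6S)‑3,6‑dibromo‑2,5,7‑trichloro‑2,6‑dimethylheptan‑1‑ol F8. The ligand enantiomer that gives the (2R,3R) product, and the regiochemistry (chloride at the tertiary carbon), would have to be confirmed experimentally. TEMPO/PhI(OAc)2 in MeCN/H2O oxidises F8 to acid 23.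

**Further compounds**

F1 | step 9 | (3R,4R)‑4‑{2‑[(tert‑butyldiphenylsilyl)oxy]ethyl}‑3‑hydroxy‑3‑methyloxetan‑2‑one | C[C@]1(O)C(=O)O[C@@H]1CCO[Si](c1ccccc1)(c1ccccc1)C(C)(C)C
F2 | step 9 | (2S,3S)‑5‑[(tert‑butyldiphenylsilyl)oxy]‑3‑chloro‑2‑hydroxy‑2‑methylpentanoic acid | OC(=O)[C@](C)(O)[C@@H](Cl)CCO[Si](c1ccccc1)(c1ccccc1)C(C)(C)C
F3 | step 9 | (2S,3S)‑5‑[(tert‑butyldiphenylsilyl)oxy]‑3‑chloro‑2‑methylpentane‑1,2‑diol | OC[C@](C)(O)[C@@H](Cl)CCO[Si](c1ccccc1)(c1ccccc1)C(C)(C)C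
F4 | step 9 | (2S,3S)‑5‑[(tert‑butyldiphenylsilyl)oxy]‑1,3‑dichloro‑2‑methylpentan‑2‑ol | ClC[C@](C)(O)[C@@H](Cl)CCO[Si](c1ccccc1)(c1ccccc1)C(C)(C)C
F5 | step 7 | (2R,3S)‑2‑bromo‑5‑[(tert‑butyldiphenylsilyl)oxy]‑3‑chloro‑2‑methylpentanoyl chloride | ClC(=O)[C@](C)(Br)[C@@H](Cl)CCO[Si](c1ccccc1)(c1ccccc1)C(C)(C)C
F6 | step 15 | ethyl (2Z,5S,6S)‑6‑bromo‑5,7‑dichloro‑2,6‑dimethylhept‑2‑enoate | CCOC(=O)/C(C)=C\C[C@H](Cl)[C@@](C)(Br)CCl
F7 | step 15 | (2Z,5S,6S)‑6‑bromo‑5,7‑dichloro‑2,6‑dimethylhept‑2‑en‑1‑ol | OC/C(C)=C\C[C@H](Cl)[C@@](C)(Br)CCl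
F8 | step 15 | (2R,3R,5S,6S)‑3,6‑dibromo‑2,5,7‑trichloro‑2,6‑dimethylheptan‑1‑ol | OC[C@@](C)(Cl)[C@H](Br)C[C@H](Cl)[C@@](C)(Br)CCl
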